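**Remark on the chemistry:** the catalogue entry is taken to be the acid encoded by the SMILES, i.e. (3S,6R), with the methoxy group and the carboxymethyl arm cis on the 1,2-dioxane.

## The problem

Target 25 is a 1,2-dioxane (ring O1–O2–C3–C4–C5–C6). C3 (S) carries a CH2CO2H arm. C6 (R) is a methoxy peroxyketal carbon carrying a sixteen-carbon chain with a 4-yne, a 6E-alkene and a methyl ketone at C15. There are only two stereocentres, 1,4 across the peroxide, and no centre in the side chain that could relay chirality to the ring. C6 is a ketal carbon and can epimerise under acid through a peroxycarbenium ion. With the C3 arm equatorial, the anomeric effect favours axial OMe and an equatorial chain, which is the required cis isomer. C3 is therefore the one centre that must be set absolutely, and it can then govern C6.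

The O–O bond will not survive hydrides, low-valent metals in excess, phosphines or radicals. The C3–H invites Kornblum–DeLaMare cleavage by base, the β-peroxy acid can undergo E1cB ring opening, and the peroxyketal is acid-labile. The enyne and the methyl ketone would not pass through an oxygenation, a diimide reduction or a peracid step, so the chain has to be attached last and the peroxide made before it.

The enabling feature is that C3 and C6 sit on O2 and O1 and are 1,4 to each other, while the carboxyl carbon of the arm is two bonds from C3. Bonding that carbon to C6 gives a six-membered carbocycle (C3, CH2, C=O carbon, C6, C5, C4). The dioxane then becomes the peroxide bridge of a 2,3-dioxabicyclo[2.2.2]octane, the skeleton that singlet oxygen makes from a cyclohexa-1,3-diene.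

## Retrosynthesis

**25 ⇒ 20 + 24.** The C5'–C6' bond between the alkyne and the alkene is cut (Sonogashira). Cutting the alkene (olefination) or the C3'–C4' bond (acetylide alkylation) would need carbanions next to a peroxide and a free acid. The chosen cut needs only an amine base and takes the E geometry from iodide 24. It leaves alkyne acid 20, which holds both stereocentres. The forward step must spare the O–O bond.

**24 ⇒ 23 ⇒ 22 ⇒ 21.** The vinyl iodide comes from aldehyde 23 by one-carbon iodo-olefination, 23 from hydroxy ketone 22, and the methyl ketone from the terminal alkene of dec-9-en-1-ol 21, which already holds ten of the eleven carbons.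

**20 ⇒ 19.** The alkyne C–H is traded for C–Si. A triisopropylsilyl cap hides the alkyne from borane, diimide and peracid and is removed only when the ring is finished.

**19 ⇒ 17 (through 18).** The C6–OMe bond is cut and the carboxyl oxygen is joined to C6, giving peroxy lactone 18. Removing that oxygen gives ketone 17, in which C6 is bonded to the carbonyl carbon. The neighbouring cut, O1–C6 to a γ-hydroperoxy ketone, would leave C3 to be set on an open chain. This cut keeps C3 inside a rigid bicycle and brings the arm in at the acid oxidation level. The forward reaction asks the peroxy-bearing bridgehead to migrate in a Baeyer–Villiger step, the least charted demand of the route.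

**17 ⇒ 16 ⇒ 15 ⇒ 14.** These are functional-group changes: ketone from alcohol, alcohol from silyl ether, and the saturated C4–C5 unit from the alkene that the cycloaddition leaves behind.

**14 ⇒ 13.** Both C–O bonds of the peroxide bridge (C1–O2 and C4–O3 of the bicycle, later C6–O1 and C3–O2) are cut at once. The precursor is monocyclic dienyl silyl ether 13 with one stereocentre. The forward step needs face selectivity, which the silyloxy group next to the substituted diene terminus supplies.

**13 ⇒ 12 ⇒ 10.** The unsubstituted diene double bond is traced to the carbonyl of enone 10 through cross-conjugated dienyl triflate 12. Kinetic enolisation fixes the position of the new double bond. Eliminative routes would risk loss of silanol and aromatisation.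

**10 ⇒ 8 + 4 (through 9).** The ring–chain sp2–sp3 bond is cut (B-alkyl Suzuki–Miyaura). β-Iodoenone 8 is an ideal electrophile, and the borane comes from terminal alkene 4 without touching the silyl alkyne. A cuprate or Stork–Danheiser approach would need a preformed functionalised organometallic.

**8 ⇒ 7 ⇒ 6 ⇒ 5 and 4 ⇒ 1 + 2 (through 3).** The γ-oxygen of 8 is the original carbinol. The enone carbonyl comes from allylic oxidation of 7, the silyl ether from alcohol 6, and the stereocentre from CBS reduction of iodoenone 5. Enyne 4 comes from silylacetylene 1 and allyl bromide 2.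

## Roads not taken

**Alternative 1:** The O1–C6 bond is cut. Hydroperoxy dimethyl ketal A1 would close in acidic methanol to dioxane A2, the hydroperoxide displacing methanol at C6 while reversible ionisation funnels both ketal epimers to one.
- Merits: the ring closure is well-trodden chemistry for 6-methoxy-1,2-dioxanes. It uses the same thermodynamic control at C6 as the chosen plan, and in ring-forming precedent it is the stronger road.
- Weak points: the secondary hydroperoxide of A1 must be made enantiopure, in practice by displacing a sulfonate with hydrogen peroxide, which is slow, competes with elimination and handles a free hydroperoxide. The arm arrives as a protected hydroxyethyl group and needs deprotection and oxidation with the peroxide in place.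
- Comparison: the chosen plan sets C3 in a concerted cycloaddition and delivers the carboxyl directly. It pays with an oxygen insertion that has no direct precedent. Alternative 1 is therefore kept as the fallback for that step.

**Alternative 2:** The C3–C4 and O1–C6 bonds are cut. A Lewis acid would ionise methoxy silylperoxy acetal A3, and methoxycyclopropane A4 would attack the peroxycarbenium ion and be trapped by the silylperoxy oxygen to give ester A5.
- Merits: it is the shortest and most convergent road, and the arm arrives as an ester at the right oxidation level. In step count it beats the chosen plan clearly.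
- Weak points: the peroxycarbenium ion from A3 is planar and racemic, so nothing controls C3 absolutely. Capture of such an ion by a donor cyclopropane is an extrapolation from allylsilane and enol ether additions. A4 can simply ionise to a ketone under the Lewis acid.
- Comparison: the chosen plan is longer, but it gives absolute control from a catalytic reduction and a cycloaddition of a well-known type.

**Alternative 3:** The C4=C5 bond is cut. Acyclic peroxyketal A6 would close by ring-closing metathesis with the second-generation Grubbs catalyst, RuCl2(=CHPh)(H2IMes)(PCy3), to dihydrodioxine A7.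
- Merits: the closure is catalytic and neutral, and metathesis of diallyl peroxides has precedent. Like the chosen plan it ends in a dihydrodioxine that diimide can saturate.
- Weak points: A6 needs an enantiopure allylic hydroperoxide and a vinyl-substituted peroxyketal carbon whose configuration is fixed before ring closure, with no simple way to correct it. The quaternary allylic centre slows metathesis, and ruthenium carbenes can degrade peroxides. The arm again needs later oxidation.
- Comparison: the chosen plan forms both C–O bonds stereospecifically in the ring-closing event and lets C6 settle under thermodynamic control afterwards.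

Key step: step 8

## Route

Step 1
Reactants: 1 (triisopropylsilyl)acetylene; 2 allyl bromide
Product: 4 triisopropyl(pent-4-en-1-yn-1-yl)silane, via [(triisopropylsilyl)ethynyl]magnesium bromide 3 (not isolated)
Conditions: EtMgBr, THF, 0 → 40 °C; then CuBr·SMe2 (5 mol%), 2, THF, 50 °C
Reagents that add atoms: none
Why: Copper-catalysed allylation of an alkynyl Grignard reagent is a standard route to skipped enynes; allyl bromide gives the same product by direct or allylic substitution.

Step 2
Reactants: 5 2-iodocyclohex-2-en-1-one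
Product: 6 (R)-2-iodocyclohex-2-en-1-ol
Conditions: (S)-1-methyl-3,3-diphenyltetrahydro-1H,3H-pyrrolo[1,2-c][1,3,2]oxazaborole (10 mol%), BH3·SMe2, THF, −20 °C; MeOH quench
Reagents that add atoms: none
Why: CBS reduction; α-halo enones are among the best substrates because the iodoalkenyl side acts as the large group, so the (S)-oxazaborolidine should deliver hydride to give the (R)-carbinol, the stereocentre that later steers the cycloaddition.

Step 3
Reactants: 6 (R)-2-iodocyclohex-2-en-1-ol
Product: 7 (R)-tert-butyl[(2-iodocyclohex-2-en-1-yl)oxy]dimethylsilane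
Conditions: TBSCl, imidazole, DMF, rt
Reagents that add atoms: tert-butyldimethylsilyl chloride, CC(C)(C)[Si](C)(C)Cl
Why: Routine silylation of a secondary allylic alcohol; the bulky ether survives the oxidation, coupling and enolate steps and later blocks one diene face.

Step 4
Reactants: 7 (R)-tert-butyl[(2-iodocyclohex-2-en-1-yl)oxy]dimethylsilane
Product: 8 (R)-4-[(tert-butyldimethylsilyl)oxy]-3-iodocyclohex-2-en-1-one
Conditions: CrO3, 3,5-dimethylpyrazole, CH2Cl2, −20 °C
Reagents that add atoms: chromium trioxide, O=[Cr](=O)=O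
Why: Allylic oxidation of a cyclohexene to the enone with the hexavalent chromium–dimethylpyrazole complex; C4 is the only allylic methylene, and the stereocentre is not involved.

Step 5
Reactants: 4 triisopropyl(pent-4-en-1-yn-1-yl)silane; 8 (R)-4-[(tert-butyldimethylsilyl)oxy]-3-iodocyclohex-2-en-1-one
Product: 10 (R)-4-[(tert-butyldimethylsilyl)oxy]-3-[5-(triisopropylsilyl)pent-4-yn-1-yl]cyclohex-2-en-1-one, via alkylborane 9 (not isolated)
Conditions: 4, 9-BBN, THF, 0 °C → rt; then 8, PdCl2(dppf) (5 mol%), AsPh3 (5 mol%), K3PO4 (aq.), DMF, rt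
Reagents that add atoms: none
Why: 9-BBN hydroborates the terminal alkene much faster than the hindered silyl alkyne, and B-alkyl Suzuki–Miyaura coupling with β-iodoenones is well established; room temperature and a mild base protect the γ-stereocentre.

Step 6
Reactants: 10 (R)-4-[(tert-butyldimethylsilyl)oxy]-3-[5-(triisopropylsilyl)pent-4-yn-1-yl]cyclohex-2-en-1-one
Product: 12 (R)-4-[(tert-butyldimethylsilyl)oxy]-5-[5-(triisopropylsilyl)pent-4-yn-1-yl]cyclohexa-1,5-dien-1-yl trifluoromethanesulfonate, via lithium dienolate 11 (not isolated)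
Conditions: LiN(iPr)2, THF, −78 °C; then PhNTf2, −78 → 0 °C
Reagents that add atoms: N-phenylbis(trifluoromethanesulfonimide), O=S(=O)(N(c1ccccc1)S(=O)(=O)C(F)(F)F)C(F)(F)F
Why: Kinetic deprotonation of a cyclohexenone occurs at the α'-methylene and gives the cross-conjugated dienolate, which is O-triflated; the γ-hydrogen at the stereocentre is left alone at −78 °C.

Step 7
Reactants: 12 (R)-4-[(tert-butyldimethylsilyl)oxy]-5-[5-(triisopropylsilyl)pent-4-yn-1-yl]cyclohexa-1,5-dien-1-yl trifluoromethanesulfonate
Product: 13 (R)-tert-butyldimethyl({2-[5-(triisopropylsilyl)pent-4-yn-1-yl]cyclohexa-2,4-dien-1-yl}oxy)silane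
Conditions: Pd(OAc)2 (5 mol%), PPh3 (10 mol%), HCO2H, Et3N, DMF, 40 °C
Reagents that add atoms: none
Why: Palladium-catalysed formate reduction of a dienyl triflate replaces C–OTf by C–H without moving the double bonds; formate avoids tin hydride, which could add to the alkyne, and the mildly basic medium discourages loss of silanol to the arene.

Step 8
Reactants: 13 (R)-tert-butyldimethyl({2-[5-(triisopropylsilyl)pent-4-yn-1-yl]cyclohexa-2,4-dien-1-yl}oxy)silane
Product: 14 (1R,4R,7R)-7-[(tert-butyldimethylsilyl)oxy]-1-[5-(triisopropylsilyl)pent-4-yn-1-yl]-2,3-dioxabicyclo[2.2.2]oct-5-ene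
Conditions: O2, 5,10,15,20-tetraphenylporphyrin (1 mol%), hν (visible), CH2Cl2, −78 °C
Reagents that add atoms: dioxygen, O=O
Why: Sensitised singlet oxygen adds suprafacially across the termini of the ring-locked s-cis diene in a concerted [4+2] cycloaddition, forming C1–O2 and C4–O3 together. The closest known reaction type is the photooxygenation of cyclohexa-1,3-dienes to 2,3-dioxabicyclo[2.2.2]octenes with facial control by an allylic oxygen substituent. The 1,2-dioxine ring (O2–O3–C4–C5=C6–C1) closes in this single cycloaddition event as the new bridge of the bicycle. Both new stereocentres, C1 and C4, are fixed at once by the face that is attacked, and that face is controlled by the (R)-silyloxy carbon next to the substituted terminus. Allylic 1,2-strain with the side chain should hold the silyloxy group pseudoaxial, so that it screens its own face sterically and by lone-pair repulsion, and oxygen should enter anti to it. The step needs face selectivity and chemoselectivity over the ene reaction; the cisoid diene, the aprotic solvent and the low temperature favour the cycloaddition, and the silyl alkyne is inert to singlet oxygen. Any syn adduct is a diastereomer and must be removed here or at 15 or 16, because after oxidation at C7 it would become the enantiomer of 17.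

Step 9
Reactants: 14 (1R,4R,7R)-7-[(tert-butyldimethylsilyl)oxy]-1-[5-(triisopropylsilyl)pent-4-yn-1-yl]-2,3-dioxabicyclo[2.2.2]oct-5-ene
Product: 15 (1R,4S,6R)-6-[(tert-butyldimethylsilyl)oxy]-1-[5-(triisopropylsilyl)pent-4-yn-1-yl]-2,3-dioxabicyclo[2.2.2]octane
Conditions: KO2C–N=N–CO2K, AcOH, CH2Cl2, −20 → 0 °C
Reagents that add atoms: none
Why: Diimide reduces the strained bicyclic alkene by concerted hydrogen transfer without breaking the O–O bond, the standard way to saturate unsaturated endoperoxides; the hindered silyl alkyne reacts far more slowly.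

Step 10
Reactants: 15 (1R,4S,6R)-6-[(tert-butyldimethylsilyl)oxy]-1-[5-(triisopropylsilyl)pent-4-yn-1-yl]-2,3-dioxabicyclo[2.2.2]octane
Product: 16 (1S,4R,5R)-4-[5-(triisopropylsilyl)pent-4-yn-1-yl]-2,3-dioxabicyclo[2.2.2]octan-5-ol
Conditions: HF·pyridine, pyridine, THF, 0 °C → rt
Reagents that add atoms: none
Why: Buffered hydrogen fluoride cleaves the silyl ether but not the alkynyl C–Si bond, and it avoids the basic fluoride that could trigger Kornblum–DeLaMare cleavage at the bridgehead C–H.

Step 11
Reactants: 16 (1S,4R,5R)-4-[5-(triisopropylsilyl)pent-4-yn-1-yl]-2,3-dioxabicyclo[2.2.2]octan-5-ol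
Product: 17 (1S,4R)-4-[5-(triisopropylsilyl)pent-4-yn-1-yl]-2,3-dioxabicyclo[2.2.2]octan-5-one
Conditions: Dess–Martin periodinane, NaHCO3, CH2Cl2, 0 °C
Reagents that add atoms: none
Why: Dess–Martin oxidation is neutral and non-reducing, so the peroxide survives, and the buffer keeps the enolisable β-peroxy ketone from eliminating; the carbinol centre is erased, and the ketone is used promptly.

Step 12
Reactants: 17 (1S,4R)-4-[5-(triisopropylsilyl)pent-4-yn-1-yl]-2,3-dioxabicyclo[2.2.2]octan-5-one
Product: 19 2-[(3S,6R)-6-methoxy-6-[5-(triisopropylsilyl)pent-4-yn-1-yl]-1,2-dioxan-3-yl]acetic acid, via peroxy lactone 18 (not isolated)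
Conditions: mCPBA, NaHCO3, CH2Cl2, 0 °C; cold aq. NaHCO3 wash; then camphorsulfonic acid (cat.), MeOH, 0 °C; pyridine quench
Reagents that add atoms: 3-chloroperoxybenzoic acid, O=C(OO)c1cccc(Cl)c1; methanol, CO
Why: Proposed new method: the peracid should add to the strained, inductively activated ketone, and in the Criegee adduct the tertiary peroxy-bearing bridgehead, which can carry positive charge as an incipient peroxycarbenium centre, should migrate with retention in preference to the methylene, while the O–O bond lies gauche to the breaking C–C bond and so is poorly placed for a Grob-type fragmentation; the closest known reaction type is the Baeyer–Villiger oxidation of α-alkoxy bridged ketones such as 7-oxabicyclo[2.2.1]heptan-2-ones, which gives acyloxy acetals by bridgehead migration; acid in methanol should then ionise acyloxy peroxyketal 18 by alkyl–oxygen cleavage to free the acid, and methanol should add to the peroxycarbenium ion to give axial OMe cis to the equatorial C3 arm, the epimer that reversible ionisation also favours.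

Step 13
Reactants: 19 2-[(3S,6R)-6-methoxy-6-[5-(triisopropylsilyl)pent-4-yn-1-yl]-1,2-dioxan-3-yl]acetic acid
Product: 20 2-[(3S,6R)-6-methoxy-6-(pent-4-yn-1-yl)-1,2-dioxan-3-yl]acetic acid
Conditions: Bu4NF (2.5 equiv), THF, 0 °C → rt
Reagents that add atoms: none
Why: Fluoride-induced protodesilylation of a silyl alkyne; the acid is present as its carboxylate, which cannot undergo E1cB ring opening, and the axial C3–H of the chair dioxane is poorly aligned for base-induced peroxide cleavage.

Step 14
Reactants: 21 dec-9-en-1-ol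
Product: 22 10-hydroxydecan-2-one
Conditions: PdCl2 (10 mol%), CuCl, O2 (1 atm), DMF/H2O, rt
Reagents that add atoms: water, O
Why: Tsuji–Wacker oxidation converts a terminal alkene into the methyl ketone by Markovnikov hydroxypalladation; a remote primary alcohol is tolerated.

Step 15
Reactants: 22 10-hydroxydecan-2-one
Product: 23 9-oxodecanal
Conditions: Dess–Martin periodinane, NaHCO3, CH2Cl2, rt
Reagents that add atoms: none
Why: Dess–Martin oxidation of a primary alcohol stops at the aldehyde and leaves the ketone untouched.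

Step 16
Reactants: 23 9-oxodecanal
Product: 24 (E)-11-iodoundec-10-en-2-one
Conditions: CrCl2, CHI3, THF, 0 °C → rt
Reagents that add atoms: iodoform, IC(I)I
Why: Takai olefination with the geminal dichromium reagent from iodoform and divalent chromium gives E-vinyl iodides from aldehydes and does not react with ketones at a comparable rate.

Step 17
Reactants: 20 2-[(3S,6R)-6-methoxy-6-(pent-4-yn-1-yl)-1,2-dioxan-3-yl]acetic acid; 24 (E)-11-iodoundec-10-en-2-one
Product: 25 2-[(3S,6R)-6-methoxy-6-[(6E)-15-oxohexadec-6-en-4-yn-1-yl]-1,2-dioxan-3-yl]acetic acid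
Conditions: PdCl2(PPh3)2 (5 mol%), CuI (10 mol%), Et3N, THF (degassed), rt
Reagents that add atoms: none
Why: Sonogashira coupling of a terminal alkyne with an E-vinyl iodide proceeds at room temperature with retention of alkene geometry; the acid is carried as its ammonium salt, and a monocyclic dialkyl peroxyketal should outlast the brief exposure to zerovalent palladium.

## Compound list

1 | (triisopropylsilyl)acetylene | C#C[Si](C(C)C)(C(C)C)C(C)C | starting material
2 | allyl bromide | C=CCBr | starting material
3 | [(triisopropylsilyl)ethynyl]magnesium bromide | CC(C)[Si](C#C[Mg]Br)(C(C)C)C(C)C | intermediate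
4 | triisopropyl(pent-4-en-1-yn-1-yl)silane | C=CCC#C[Si](C(C)C)(C(C)C)C(C)C | intermediate
5 | 2-iodocyclohex-2-en-1-one | O=C1CCCC=C1I | starting material
6 | (R)-2-iodocyclohex-2-en-1-ol | O[C@@H]1CCCC=C1I | intermediate
7 | (R)-tert-butyl[(2-iodocyclohex-2-en-1-yl)oxy]dimethylsilane | CC(C)(C)[Si](C)(C)O[C@@H]1CCCC=C1I | intermediate
8 | (R)-4-[(tert-butyldimethylsilyl)oxy]-3-iodocyclohex-2-en-1-one | CC(C)(C)[Si](C)(C)O[C@@H]1CCC(=O)C=C1I | intermediate
9 | 9-[5-(triisopropylsilyl)pent-4-yn-1-yl]-9-borabicyclo[3.3.1]nonane | CC(C)[Si](C#CCCCB1C2CCCC1CCC2)(C(C)C)C(C)C | intermediate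
10 | (R)-4-[(tert-butyldimethylsilyl)oxy]-3-[5-(triisopropylsilyl)pent-4-yn-1-yl]cyclohex-2-en-1-one | CC(C)(C)[Si](C)(C)O[C@@H]1CCC(=O)C=C1CCCC#C[Si](C(C)C)(C(C)C)C(C)C | intermediate
11 | lithium (R)-4-[(tert-butyldimethylsilyl)oxy]-5-[5-(triisopropylsilyl)pent-4-yn-1-yl]cyclohexa-1,5-dien-1-olate | CC(C)(C)[Si](C)(C)O[C@@H]1CC=C(O[Li])C=C1CCCC#C[Si](C(C)C)(C(C)C)C(C)C | intermediate
12 | (R)-4-[(tert-butyldimethylsilyl)oxy]-5-[5-(triisopropylsilyl)pent-4-yn-1-yl]cyclohexa-1,5-dien-1-yl trifluoromethanesulfonate | CC(C)(C)[Si](C)(C)O[C@@H]1CC=C(OS(=O)(=O)C(F)(F)F)C=C1CCCC#C[Si](C(C)C)(C(C)C)C(C)C | intermediate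
13 | (R)-tert-butyldimethyl({2-[5-(triisopropylsilyl)pent-4-yn-1-yl]cyclohexa-2,4-dien-1-yl}oxy)silane | CC(C)(C)[Si](C)(C)O[C@@H]1CC=CC=C1CCCC#C[Si](C(C)C)(C(C)C)C(C)C | intermediate
14 | (1R,4R,7R)-7-[(tert-butyldimethylsilyl)oxy]-1-[5-(triisopropylsilyl)pent-4-yn-1-yl]-2,3-dioxabicyclo[2.2.2]oct-5-ene (silyloxy syn to the alkene bridge) | CC(C)(C)[Si](C)(C)O[C@@H]1C[C@@H]2C=C[C@@]1(CCCC#C[Si](C(C)C)(C(C)C)C(C)C)OO2 | intermediate
15 | (1R,4S,6R)-6-[(tert-butyldimethylsilyl)oxy]-1-[5-(triisopropylsilyl)pent-4-yn-1-yl]-2,3-dioxabicyclo[2.2.2]octane | CC(C)(C)[Si](C)(C)O[C@@H]1C[C@@H]2CC[C@@]1(CCCC#C[Si](C(C)C)(C(C)C)C(C)C)OO2 | intermediate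
16 | (1S,4R,5R)-4-[5-(triisopropylsilyl)pent-4-yn-1-yl]-2,3-dioxabicyclo[2.2.2]octan-5-ol | O[C@@H]1C[C@@H]2CC[C@@]1(CCCC#C[Si](C(C)C)(C(C)C)C(C)C)OO2 | intermediate
17 | (1S,4R)-4-[5-(triisopropylsilyl)pent-4-yn-1-yl]-2,3-dioxabicyclo[2.2.2]octan-5-one | O=C1C[C@@H]2CC[C@@]1(CCCC#C[Si](C(C)C)(C(C)C)C(C)C)OO2 | intermediate
18 | (1R,5S)-1-[5-(triisopropylsilyl)pent-4-yn-1-yl]-2,6,7-trioxabicyclo[3.2.2]nonan-3-one | O=C1C[C@@H]2CC[C@](CCCC#C[Si](C(C)C)(C(C)C)C(C)C)(O1)OO2 | intermediate
19 | 2-[(3S,6R)-6-methoxy-6-[5-(triisopropylsilyl)pent-4-yn-1-yl]-1,2-dioxan-3-yl]acetic acid | CO[C@@]1(CCCC#C[Si](C(C)C)(C(C)C)C(C)C)CC[C@@H](CC(=O)O)OO1 | intermediate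
20 | 2-[(3S,6R)-6-methoxy-6-(pent-4-yn-1-yl)-1,2-dioxan-3-yl]acetic acid | CO[C@@]1(CCCC#C)CC[C@@H](CC(=O)O)OO1 | intermediate
21 | dec-9-en-1-ol | C=CCCCCCCCCO | starting material
22 | 10-hydroxydecan-2-one | CC(=O)CCCCCCCCO | intermediate
23 | 9-oxodecanal | CC(=O)CCCCCCCC=O | intermediate
24 | (E)-11-iodoundec-10-en-2-one | CC(=O)CCCCCCC/C=C/I | intermediate
25 | 2-[(3S,6R)-6-methoxy-6-[(6E)-15-oxohexadec-6-en-4-yn-1-yl]-1,2-dioxan-3-yl]acetic acid | CO[C@@]1(CCCC#C/C=C/CCCCCCCC(C)=O)CC[C@@H](CC(=O)O)OO1 | target

## Step count and risks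

Total step count: 17. Longest linear sequence: 13 steps (steps 2–13 and 17, from 5).

**Step 12 (proposed new method).**
- What may go wrong: fragmentation of the peracid adduct with loss of the O–O bond, migration of the methylene instead of the peroxy-bearing carbon, or β-elimination of the peroxide from the enolisable ketone before insertion.
- Fallback: it gives up the excision and builds the ring by established hydroperoxide chemistry, setting out from 4 and returning at 19.
  - Commercial methyl 4-oxobutanoate is allylated (Brown allylation) with (−)-B-allyldiisopinocampheylborane to methyl (R)-4-hydroxyhept-6-enoate F1, which lactonises on acidic work-up to (R)-5-allyldihydrofuran-2(3H)-one F2.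
  - Borane 9, made from 4 as in step 5, is iodinated (I2, NaOMe) to (5-iodopent-1-yn-1-yl)triisopropylsilane F3, and lithium–iodine exchange (tBuLi, −78 °C) gives [5-(triisopropylsilyl)pent-4-yn-1-yl]lithium F4.
  - Addition of F4 to F2 at −78 °C gives (R)-4-hydroxy-12-(triisopropylsilyl)dodec-1-en-11-yn-7-one F5, and mesylation (MsCl, Et3N) gives (R)-7-oxo-12-(triisopropylsilyl)dodec-1-en-11-yn-4-yl methanesulfonate F6.
  - Displacement with inversion by hydrogen peroxide (H2O2, KOH, 18-crown-6) gives (S)-4-hydroperoxy-12-(triisopropylsilyl)dodec-1-en-11-yn-7-one F7, which exists largely as its cyclic peroxyhemiketal.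
  - Camphorsulfonic acid in methanol converts F7, under the same thermodynamic control as in step 12, into (3R,6S)-3-methoxy-6-(prop-2-en-1-yl)-3-[5-(triisopropylsilyl)pent-4-yn-1-yl]-1,2-dioxane F8.
  - Ozonolysis of the terminal alkene (O3, CH2Cl2, −78 °C, dye end point; Me2S) gives 2-[(3S,6R)-6-methoxy-6-[5-(triisopropylsilyl)pent-4-yn-1-yl]-1,2-dioxan-3-yl]acetaldehyde F9, and Pinnick oxidation (NaClO2, NaH2PO4, 2-methylbut-2-ene) gives 19.

**Step 8 (key step).**
- What may go wrong: poor facial selectivity because the small, linear dienophile slips past the silyl ether, competing ene hydroperoxidation at the trisubstituted terminus, or loss of silanol from 13 to the arene before oxygenation. Syn adduct carried forward would erode the enantiomeric purity of 17.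
- Fallback: steric steering is replaced by hydrogen-bond steering in the mirror-image series, setting out from 5 and returning at 17.
  - Reduction of 5 with the (R)-oxazaborolidine gives (S)-2-iodocyclohex-2-en-1-ol F10.
  - Steps 3–7 applied to F10 give in turn (S)-tert-butyl[(2-iodocyclohex-2-en-1-yl)oxy]dimethylsilane F11, (S)-4-[(tert-butyldimethylsilyl)oxy]-3-iodocyclohex-2-en-1-one F12, (S)-4-[(tert-butyldimethylsilyl)oxy]-3-[5-(triisopropylsilyl)pent-4-yn-1-yl]cyclohex-2-en-1-one F13, its lithium dienolate F14, the (S)-dienyl triflate F15 and (S)-tert-butyldimethyl({2-[5-(triisopropylsilyl)pent-4-yn-1-yl]cyclohexa-2,4-dien-1-yl}oxy)silane F16.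
  - Buffered Bu4NF frees (S)-2-[5-(triisopropylsilyl)pent-4-yn-1-yl]cyclohexa-2,4-dien-1-ol F17.
  - Photooxygenation of F17 in a non-polar solvent, where the hydroxyl group directs singlet oxygen to its own face, should give (1R,4R,5S)-4-[5-(triisopropylsilyl)pent-4-yn-1-yl]-2,3-dioxabicyclo[2.2.2]oct-7-en-5-ol F18, with the same bridgehead configuration as 14.
  - Diimide reduction gives (1S,4R,5S)-4-[5-(triisopropylsilyl)pent-4-yn-1-yl]-2,3-dioxabicyclo[2.2.2]octan-5-ol F19, and Dess–Martin oxidation gives 17.

**Step 4.**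
- What may go wrong: sluggish hydrogen abstraction next to the electron-poor iodoalkene, or attack at the silyloxy-bearing allylic C–H with loss of the protecting group.
- Fallback: the order of events is reversed, setting out from 7 and returning at 10. B-alkyl Suzuki–Miyaura coupling of 7 with borane 9 gives (R)-tert-butyldimethyl({2-[5-(triisopropylsilyl)pent-4-yn-1-yl]cyclohex-2-en-1-yl}oxy)silane F20. Allylic oxidation of its electron-richer trisubstituted alkene at the ring methylene (Rh2(caprolactamate)4, tBuOOH, or CrO3–3,5-dimethylpyrazole) gives 10.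

**Step 17.**
- What may go wrong: reduction or rearrangement of the peroxide by low-valent palladium or monovalent copper, copper carboxylate formation, or acid-promoted loss of methanol from the peroxyketal.
- Fallback: the acid is masked and copper is left out, setting out from 19 and returning at 25.
  - Esterification (Me3SiCHN2, MeOH) gives methyl 2-[(3S,6R)-6-methoxy-6-[5-(triisopropylsilyl)pent-4-yn-1-yl]-1,2-dioxan-3-yl]acetate F21.
  - Bu4NF gives methyl 2-[(3S,6R)-6-methoxy-6-(pent-4-yn-1-yl)-1,2-dioxan-3-yl]acetate F22.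
  - Copper-free coupling with 24 (Pd(PPh3)4, piperidine, rt) gives methyl 2-[(3S,6R)-6-methoxy-6-[(6E)-15-oxohexadec-6-en-4-yn-1-yl]-1,2-dioxan-3-yl]acetate F23.
  - Mild saponification (LiOH, THF/H2O, 0 °C) gives 25.

## Further compounds

F1 | step 12 | methyl (R)-4-hydroxyhept-6-enoate | C=CC[C@H](O)CCC(=O)OC
F2 | step 12 | (R)-5-allyldihydrofuran-2(3H)-one | C=CC[C@H]1CCC(=O)O1
F3 | step 12 | (5-iodopent-1-yn-1-yl)triisopropylsilane | ICCCC#C[Si](C(C)C)(C(C)C)C(C)C
F4 | step 12 | [5-(triisopropylsilyl)pent-4-yn-1-yl]lithium | [Li]CCCC#C[Si](C(C)C)(C(C)C)C(C)C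
F5 | step 12 | (R)-4-hydroxy-12-(triisopropylsilyl)dodec-1-en-11-yn-7-one | C=CC[C@H](O)CCC(=O)CCCC#C[Si](C(C)C)(C(C)C)C(C)C
F6 | step 12 | (R)-7-oxo-12-(triisopropylsilyl)dodec-1-en-11-yn-4-yl methanesulfonate | C=CC[C@H](OS(C)(=O)=O)CCC(=O)CCCC#C[Si](C(C)C)(C(C)C)C(C)C
F7 | step 12 | (S)-4-hydroperoxy-12-(triisopropylsilyl)dodec-1-en-11-yn-7-one | C=CC[C@@H](OO)CCC(=O)CCCC#C[Si](C(C)C)(C(C)C)C(C)C
F8 | step 12 | (3R,6S)-3-methoxy-6-(prop-2-en-1-yl)-3-[5-(triisopropylsilyl)pent-4-yn-1-yl]-1,2-dioxane | CO[C@@]1(CCCC#C[Si](C(C)C)(C(C)C)C(C)C)CC[C@@H](CC=C)OO1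
F9 | step 12 | 2-[(3S,6R)-6-methoxy-6-[5-(triisopropylsilyl)pent-4-yn-1-yl]-1,2-dioxan-3-yl]acetaldehyde | CO[C@@]1(CCCC#C[Si](C(C)C)(C(C)C)C(C)C)CC[C@@H](CC=O)OO1
F10 | step 8 | (S)-2-iodocyclohex-2-en-1-ol | O[C@H]1CCCC=C1I
F11 | step 8 | (S)-tert-butyl[(2-iodocyclohex-2-en-1-yl)oxy]dimethylsilane | CC(C)(C)[Si](C)(C)O[C@H]1CCCC=C1I
F12 | step 8 | (S)-4-[(tert-butyldimethylsilyl)oxy]-3-iodocyclohex-2-en-1-one | CC(C)(C)[Si](C)(C)O[C@H]1CCC(=O)C=C1I
F13 | step 8 | (S)-4-[(tert-butyldimethylsilyl)oxy]-3-[5-(triisopropylsilyl)pent-4-yn-1-yl]cyclohex-2-en-1-one | CC(C)(C)[Si](C)(C)O[C@H]1CCC(=O)C=C1CCCC#C[Si](C(C)C)(C(C)C)C(C)C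
F14 | step 8 | lithium (S)-4-[(tert-butyldimethylsilyl)oxy]-5-[5-(triisopropylsilyl)pent-4-yn-1-yl]cyclohexa-1,5-dien-1-olate | CC(C)(C)[Si](C)(C)O[C@H]1CC=C(O[Li])C=C1CCCC#C[Si](C(C)C)(C(C)C)C(C)C
F15 | step 8 | (S)-4-[(tert-butyldimethylsilyl)oxy]-5-[5-(triisopropylsilyl)pent-4-yn-1-yl]cyclohexa-1,5-dien-1-yl trifluoromethanesulfonate | CC(C)(C)[Si](C)(C)O[C@H]1CC=C(OS(=O)(=O)C(F)(F)F)C=C1CCCC#C[Si](C(C)C)(C(C)C)C(C)C
F16 | step 8 | (S)-tert-butyldimethyl({2-[5-(triisopropylsilyl)pent-4-yn-1-yl]cyclohexa-2,4-dien-1-yl}oxy)silane | CC(C)(C)[Si](C)(C)O[C@H]1CC=CC=C1CCCC#C[Si](C(C)C)(C(C)C)C(C)C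
F17 | step 8 | (S)-2-[5-(triisopropylsilyl)pent-4-yn-1-yl]cyclohexa-2,4-dien-1-ol | O[C@H]1CC=CC=C1CCCC#C[Si](C(C)C)(C(C)C)C(C)C
F18 | step 8 | (1R,4R,5S)-4-[5-(triisopropylsilyl)pent-4-yn-1-yl]-2,3-dioxabicyclo[2.2.2]oct-7-en-5-ol | O[C@H]1C[C@@H]2C=C[C@@]1(CCCC#C[Si](C(C)C)(C(C)C)C(C)C)OO2
F19 | step 8 | (1S,4R,5S)-4-[5-(triisopropylsilyl)pent-4-yn-1-yl]-2,3-dioxabicyclo[2.2.2]octan-5-ol | O[C@H]1C[C@@H]2CC[C@@]1(CCCC#C[Si](C(C)C)(C(C)C)C(C)C)OO2
F20 | step 4 | (R)-tert-butyldimethyl({2-[5-(triisopropylsilyl)pent-4-yn-1-yl]cyclohex-2-en-1-yl}oxy)silane | CC(C)(C)[Si](C)(C)O[C@@H]1CCCC=C1CCCC#C[Si](C(C)C)(C(C)C)C(C)C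
F21 | step 17 | methyl 2-[(3S,6R)-6-methoxy-6-[5-(triisopropylsilyl)pent-4-yn-1-yl]-1,2-dioxan-3-yl]acetate | CO[C@@]1(CCCC#C[Si](C(C)C)(C(C)C)C(C)C)CC[C@@H](CC(=O)OC)OO1
F22 | step 17 | methyl 2-[(3S,6R)-6-methoxy-6-(pent-4-yn-1-yl)-1,2-dioxan-3-yl]acetate | CO[C@@]1(CCCC#C)CC[C@@H](CC(=O)OC)OO1
F23 | step 17 | methyl 2-[(3S,6R)-6-methoxy-6-[(6E)-15-oxohexadec-6-en-4-yn-1-yl]-1,2-dioxan-3-yl]acetate | CO[C@@]1(CCCC#C/C=C/CCCCCCCC(C)=O)CC[C@@H](CC(=O)OC)OO1
A1 | alternative 1 | (S)-tert-butyl{[3-hydroperoxy-6,6-dimethoxy-11-(triisopropylsilyl)undec-10-yn-1-yl]oxy}diphenylsilane | COC(OC)(CCCC#C[Si](C(C)C)(C(C)C)C(C)C)CC[C@H](OO)CCO[Si](C(C)(C)C)(c1ccccc1)c1ccccc1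
A2 | alternative 1 | 6-methoxy-3-[2-(tert-butyldiphenylsilyloxy)ethyl]-6-[5-(triisopropylsilyl)pent-4-yn-1-yl]-1,2-dioxane, target configuration at both ring carbons | CO[C@@]1(CCCC#C[Si](C(C)C)(C(C)C)C(C)C)CC[C@@H](CCO[Si](C(C)(C)C)(c2ccccc2)c2ccccc2)OO1
A3 | alternative 2 | methyl 3-methoxy-3-[(triethylsilyl)peroxy]propanoate | COC(=O)CC(OC)OO[Si](CC)(CC)CC
A4 | alternative 2 | triisopropyl[5-(1-methoxycyclopropyl)pent-1-yn-1-yl]silane | COC1(CCCC#C[Si](C(C)C)(C(C)C)C(C)C)CC1
A5 | alternative 2 | methyl 2-[(3S,6R)-6-methoxy-6-[5-(triisopropylsilyl)pent-4-yn-1-yl]-1,2-dioxan-3-yl]acetate | CO[C@@]1(CCCC#C[Si](C(C)C)(C(C)C)C(C)C)CC[C@@H](CC(=O)OC)OO1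
A6 | alternative 3 | tert-butyl{[3-({3-methoxy-8-(triisopropylsilyl)oct-1-en-7-yn-3-yl}peroxy)pent-4-en-1-yl]oxy}diphenylsilane, target-configured diastereomer | CO[C@](C=C)(CCCC#C[Si](C(C)C)(C(C)C)C(C)C)OO[C@@H](C=C)CCO[Si](C(C)(C)C)(c1ccccc1)c1ccccc1
A7 | alternative 3 | 3-methoxy-6-[2-(tert-butyldiphenylsilyloxy)ethyl]-3-[5-(triisopropylsilyl)pent-4-yn-1-yl]-3,6-dihydro-1,2-dioxine, target-configured epimer | CO[C@@]1(CCCC#C[Si](C(C)C)(C(C)C)C(C)C)C=C[C@@H](CCO[Si](C(C)(C)C)(c2ccccc2)c2ccccc2)OO1
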